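(The data come from a simulation on assumed constants; the scatter is artificial.)

Per hour is the unit to reckon in: what share of the free X does E take up in an hour?

common to all: G 1 mol%

| charge | X | E | remark | time |
|---|---|---|---|---|
| midnight | 0.20 M (fed, over 6.0 h) | 5 equiv | run made earlier |  |
| flask | 0.40 M (fed, over 6.0 h) | 5.00 equiv |  | 6.0 h |

- midnight (time / h: Q / %, X / %, J / %): 0.667: 0, 10.7, 1.7; 1.33: 1.1, 23.0, 0; 2.00: 0.3, 33.4, 1.3; 3.00: 2.8, 47.1, 0; 4.00: 1.4, 63.7, 1.5; 5.00: 4.4, 79.1, 0

(scatter of a reading: 1 percentage point)

- the species that holds most of what was charged as X, at 6.0 h (X / J / Q)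
- the largest share itself, whichever of these holds it, in percent of the X charged

- the earlier runs were read with a standard deviation of 1 percentage point
- reactions considered so far: X + E <-> Q; X + E <-> J; Q + G <-> J + G; E -> Z
- percentages count the whole charge, also what has not yet gone in
- no earlier run changes the charge of G; that part of a forecast is a guess

The midnight run gives that share. By 5.00 h the steady feed has put in 83.3% of the charge, yet the reading of X is 79.1%, so 4.23% has been taken up, a reading with its scatter. Free X has built up along the feed line, which makes a mean exposure of 2.08 h, and the ratio is a pseudo-first-order constant, k' = 0.0203 h⁻¹, an average over whatever E did in those hours. Its half-life is 34.1 h. Define the capture share L as k' times the feed time over 2, the part of the charge lost by the end of a steady feed: midnight gives L = 6.10%.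

Now the ladder for the new flask. The feed comes first, over 6.0 h. Capture is slower: E is charged twice as concentrated in this flask, so a k' doubled with it brings the half-life to 17.1 h, still longer than the feed. J shows no rise at midnight, its readings going from 1.7% to 0%. So X piles up. L lies between 6.10%, if k' does not follow the concentration, and 12.2%, if k' doubles with E falling away as it did at midnight, and I commit to X at 90.8%.

The forecast says X at 88%, the low end of my range: “X clearly remains the largest share”. The flask gives X at 92.9%, with Q at 5.63% and J at 1.50%.

    X + E ⇌ Q (K = 0.350 M⁻¹, k = 0.123 M⁻¹ h⁻¹)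
    X + E ⇌ J (K = 2.06 M⁻¹, k = 0.00227 M⁻¹ h⁻¹)
    Q + G ⇌ J + G, rate k3*[G]*[Q] forward; the back reaction follows from the equilibrium constant (k = 13.2 M⁻¹ h⁻¹)
    E → Z (k = 0.411 h⁻¹)

So this flask lost 7.13%, less than the doubled L, a ratio of 0.584. The step from E to Z, which k' already carries, holds the loss down in this flask: without it the same flask ends with X at 69.1%, not 92.9%, and with it E is down to 8.16% of its charge at 6.00 h. For a neighbour flask charged with 1.20 equiv of E, scaling L by the E charge gives 2.93%; that ratio then puts X at 98.3%, and the neighbour ends at 98.2%.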